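**Retrosynthetic overview**
1. Target 13 is cut at C10–C11: an NHC–copper allylic substitution joins the (E)-alkenylalane 12 (from cyclic alkyne 10) to allylic phosphate 11, setting the quaternary C10 and the 11E alkene in the last step.
2. The only ring is closed one step earlier (step 7): acyclic dienyne 9 is cycloisomerised by forming C16–C21, with hydrogen entering at the terminal CH2 of the isopropenyl group and leaving from the C17 methyl, as in the biosynthetic closure.
3. Both halves, 9 and 11, come from one alcohol 5. C13 is set by asymmetric conjugate reduction of enal 6, and the alkyne is made from the resulting aldehyde.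
4. Alcohol 5 comes from (2E,6E)-farnesyl acetate 1 by terminal allylic oxidation, bromination and copper-catalysed asymmetric SN2′ methylation. This builds the CH(CH3)–C(CH3)=CH2 end group that becomes both C3 and C20.

Assumption: atom labels C1–C15 follow the target chain (C1 = isopropenyl CH2, C10 = quaternary carbon, C15 = CH2 on the ring) and continue round the ring (C16 = ring CH bearing the chain, C17 = C(=CH2), C20 = CHMe, C21 = CMe2); for each asymmetric catalyst the antipode written is the one expected by analogy to give the stated configuration, and the mirror-image ligand is used instead if the first run shows the opposite sense.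

**Step 1**
Reactants: 1 (2E,6E)-farnesyl acetate [(2E,6E)-3,7,11-trimethyldodeca-2,6,10-trien-1-yl acetate]
Product: 2 (2E,6E,10E)-12-hydroxy-3,7,11-trimethyldodeca-2,6,10-trien-1-yl acetate
Conditions: SeO2 (0.1 equiv), tBuOOH (3 equiv), salicylic acid (0.1 equiv), CH2Cl2, 0 → 22 °C, stopped at partial conversion, 1 recycled
Reagents that add atoms: tert-butyl hydroperoxide, CC(C)(C)OO; selenium dioxide, O=[Se]=O (catalytic oxygen relay)
Why: Riley allylic oxidation with catalytic SeO2 and tBuOOH proceeds by an ene reaction and a [2,3]-shift at the most electron-rich, terminal trisubstituted alkene, so it oxidises the (E)-methyl group with retention of E geometry while the 2,3-alkene is deactivated by the allylic acetate.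

**Step 2**
Reactants: 2 (2E,6E,10E)-12-hydroxy-3,7,11-trimethyldodeca-2,6,10-trien-1-yl acetate
Product: 3 (2E,6E,10E)-12-bromo-3,7,11-trimethyldodeca-2,6,10-trien-1-yl acetate
Conditions: CBr4, PPh3, CH2Cl2, –20 → 0 °C
Reagents that add atoms: carbon tetrabromide, BrC(Br)(Br)Br
Why: Appel bromination replaces the primary allylic hydroxyl by bromide under neutral conditions at low temperature, without allylic transposition or E/Z scrambling.

**Step 3**
Reactants: 3 (2E,6E,10E)-12-bromo-3,7,11-trimethyldodeca-2,6,10-trien-1-yl acetate
Product: 5 (2E,6E,10S)-3,7,10,11-tetramethyldodeca-2,6,11-trien-1-ol, via acetate 4 (not isolated)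
Conditions: MeMgBr (1.2 equiv, slow addition), CuBr·SMe2 (3 mol %), (R,Rp)-Taniaphos C43H39FeNP2 (3.5 mol %), CH2Cl2, –78 °C; then iBu2AlH (2.5 equiv), –78 → 0 °C; aqueous work-up
Reagents that add atoms: methylmagnesium bromide, C[Mg]Br
Why: Copper-catalysed asymmetric allylic alkylation (SN2′) with the Cu/Taniaphos/MeMgBr system adds methyl to the CH terminus anti to bromide and shifts the alkene to give the CH(CH3)–C(CH3)=CH2 end group, the ligand choosing the alkene face to set the 10S centre (C3 and C20 of the target), after which iBu2AlH in the same flask reduces off the acetate.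

**Step 4**
Reactants: 5 (2E,6E,10S)-3,7,10,11-tetramethyldodeca-2,6,11-trien-1-ol
Product: 6 (2E,6E,10S)-3,7,10,11-tetramethyldodeca-2,6,11-trienal
Conditions: MnO2 (15 equiv), CH2Cl2, 22 °C
Reagents that add atoms: none
Why: MnO2 oxidation is selective for allylic alcohols and gives the (2E)-enal without isomerising any alkene or the stereocentre.

**Step 5**
Reactants: 6 (2E,6E,10S)-3,7,10,11-tetramethyldodeca-2,6,11-trienal
Product: 7 (3R,6E,10S)-3,7,10,11-tetramethyldodeca-6,11-dienal
Conditions: diethyl 2,6-dimethyl-1,4-dihydropyridine-3,5-dicarboxylate (Hantzsch ester, 1.1 equiv), morpholinium salt of (R)-3,3′-bis(2,4,6-triisopropylphenyl)-1,1′-binaphthyl-2,2′-diyl hydrogen phosphate (20 mol %), 1,4-dioxane, 50 °C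
Reagents that add atoms: none
Why: Counteranion-directed iminium catalysis with a Hantzsch ester (organocatalytic asymmetric transfer hydrogenation) reduces only the iminium-activated 2,3-alkene, the chiral phosphate anion steering hydride to one face of C3 to set 3R (C13 of the target), as is known for farnesal and citral.

**Step 6**
Reactants: 7 (3R,6E,10S)-3,7,10,11-tetramethyldodeca-6,11-dienal
Product: 9 (3R,6E,10S)-3,7,10,11-tetramethyldodeca-6,11-dien-1-yne, via enol nonaflate 8 (not isolated)
Conditions: C4F9SO2F (1.3 equiv), phosphazene base P2-Et (2.5 equiv), DMF, –30 → 22 °C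
Reagents that add atoms: none
Why: Enolisation and O-sulfonylation with C4F9SO2F followed by phosphazene-induced E2 elimination of the alkenyl nonaflate converts CH2–CHO into C≡CH without adding carbon, and the stereocentre is untouched because it is β to the carbonyl and cannot enolise.

**Step 7**
Reactants: 9 (3R,6E,10S)-3,7,10,11-tetramethyldodeca-6,11-dien-1-yne
Product: 10 (3R)-3-methyl-5-[(1R,3S)-2,2,3-trimethyl-6-methylidenecyclohexyl]pent-1-yne
Conditions: CoCl(C32H46N2O2) [chloro cobalt complex of N,N′-bis(3,5-di-tert-butylsalicylidene)ethane-1,2-diamine] (5 mol %), PhSiH3 (10 mol %), degassed benzene (0.03 M), 22 °C, stopped near 80 % conversion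
Reagents that add atoms: none
Why: Proposed new method: the cobalt hydride formed from the cobalt–salen chloride and PhSiH3 transfers H• only to the CH2 of the 1,1-disubstituted alkene (MHAT; the trisubstituted alkene and the alkyne are much slower acceptors), the C21 tertiary radical closes 6-endo onto C16 through a chair with the C20 methyl and the C15 chain equatorial (16R, cis to the untouched 20S centre), and divalent cobalt takes H• back from the least hindered β-position of the C17 radical, its methyl group, to give the exocyclic alkene and renew the hydride, which is the same bond, hydrogen entry and hydrogen loss as the cation–olefin closure proposed for the biosynthesis; the closest known reaction types are cobalt–salen MHAT cycloisomerisation of dienes, MHAT-initiated polyene cyclisation, and the titanocene chloride radical cyclisation of epoxygeranyl esters, which also closes 6-endo and ends in an exo-methylene group.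

**Step 8**
Reactants: 5 (2E,6E,10S)-3,7,10,11-tetramethyldodeca-2,6,11-trien-1-ol
Product: 11 diethyl (2E,6E,10S)-3,7,10,11-tetramethyldodeca-2,6,11-trien-1-yl phosphate
Conditions: ClP(O)(OEt)2, Et3N, DMAP (cat.), CH2Cl2, 0 °C
Reagents that add atoms: diethyl chlorophosphate, CCOP(=O)(Cl)OCC
Why: O-Phosphorylation of the primary allylic alcohol gives the E-allylic phosphate that serves as leaving group for copper-catalysed allylic substitution, with no stereocentre or alkene affected.

**Step 9**
Reactants: 10 (3R)-3-methyl-5-[(1R,3S)-2,2,3-trimethyl-6-methylidenecyclohexyl]pent-1-yne; 11 diethyl (2E,6E,10S)-3,7,10,11-tetramethyldodeca-2,6,11-trien-1-yl phosphate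
Product: 13 (3S,6E,10S,11E,13R)-10-ethenyl-2,3,6,10,13-pentamethyl-15-[(1R,3S)-2,2,3-trimethyl-6-methylidenecyclohexyl]pentadeca-1,6,11-triene (the target), via alkenylalane 12 (not isolated)
Conditions: 10 (1.5 equiv), iBu2AlH (1.5 equiv), hexane, 55 °C; then 11 (1.0 equiv), CuCl2·2H2O (5 mol %), silver carbene dimer Ag2(C31H29N2O3S)2 of (4S,5S)-3-(2,6-diethylphenyl)-4,5-diphenyl-1-(2-sulfonatophenyl)imidazolin-2-ylidene (2.5 mol %), THF, –15 °C
Reagents that add atoms: none
Why: syn-Hydroalumination of the terminal alkyne gives the (E)-alkenylalane (fixing 11E), and NHC–copper-catalysed enantioselective allylic substitution (SN2′) on the E-trisubstituted phosphate joins it to the methyl-bearing alkene carbon, creating the C10–C11 bond, the vinyl group and the all-carbon quaternary centre at once, with the carbene ligand choosing the face (10S) and the remote C13 centre having little influence.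

**Compound list**
1 | (2E,6E)-3,7,11-trimethyldodeca-2,6,10-trien-1-yl acetate (farnesyl acetate) | CC(=O)OC/C=C(\C)CC/C=C(\C)CCC=C(C)C | starting material
2 | (2E,6E,10E)-12-hydroxy-3,7,11-trimethyldodeca-2,6,10-trien-1-yl acetate | CC(=O)OC/C=C(\C)CC/C=C(\C)CC/C=C(\C)CO | intermediate
3 | (2E,6E,10E)-12-bromo-3,7,11-trimethyldodeca-2,6,10-trien-1-yl acetate | CC(=O)OC/C=C(\C)CC/C=C(\C)CC/C=C(\C)CBr | intermediate
4 | (2E,6E,10S)-3,7,10,11-tetramethyldodeca-2,6,11-trien-1-yl acetate | CC(=O)OC/C=C(\C)CC/C=C(\C)CC[C@H](C)C(=C)C | intermediate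
5 | (2E,6E,10S)-3,7,10,11-tetramethyldodeca-2,6,11-trien-1-ol | OC/C=C(\C)CC/C=C(\C)CC[C@H](C)C(=C)C | intermediate
6 | (2E,6E,10S)-3,7,10,11-tetramethyldodeca-2,6,11-trienal | O=C/C=C(\C)CC/C=C(\C)CC[C@H](C)C(=C)C | intermediate
7 | (3R,6E,10S)-3,7,10,11-tetramethyldodeca-6,11-dienal | O=CC[C@H](C)CC/C=C(\C)CC[C@H](C)C(=C)C | intermediate
8 | (3R,6E,10S)-3,7,10,11-tetramethyldodeca-1,6,11-trien-1-yl nonafluorobutane-1-sulfonate (E/Z mixture at C1) | FC(F)(F)C(F)(F)C(F)(F)C(F)(F)S(=O)(=O)OC=C[C@H](C)CC/C=C(\C)CC[C@H](C)C(=C)C | intermediate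
9 | (3R,6E,10S)-3,7,10,11-tetramethyldodeca-6,11-dien-1-yne | C#C[C@H](C)CC/C=C(\C)CC[C@H](C)C(=C)C | intermediate
10 | (3R)-3-methyl-5-[(1R,3S)-2,2,3-trimethyl-6-methylidenecyclohexyl]pent-1-yne (chain and ring methyl cis) | C#C[C@H](C)CC[C@@H]1C(=C)CC[C@H](C)C1(C)C | intermediate
11 | diethyl (2E,6E,10S)-3,7,10,11-tetramethyldodeca-2,6,11-trien-1-yl phosphate | CCOP(=O)(OCC)OC/C=C(\C)CC/C=C(\C)CC[C@H](C)C(=C)C | intermediate
12 | {(1E,3R)-3-methyl-5-[(1R,3S)-2,2,3-trimethyl-6-methylidenecyclohexyl]pent-1-en-1-yl}bis(2-methylpropyl)alumane | CC(C)C[Al](CC(C)C)/C=C/[C@H](C)CC[C@@H]1C(=C)CC[C@H](C)C1(C)C | intermediate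
13 | (3S,6E,10S,11E,13R)-10-ethenyl-2,3,6,10,13-pentamethyl-15-[(1R,3S)-2,2,3-trimethyl-6-methylidenecyclohexyl]pentadeca-1,6,11-triene | C=C[C@@](C)(/C=C/[C@H](C)CC[C@@H]1C(=C)CC[C@H](C)C1(C)C)CC/C=C(\C)CC[C@H](C)C(=C)C | target

**Step count**
Total: 9 steps. Longest linear sequence: 8 steps (steps 1–7 and 9); step 8 is a one-step branch from 5.

**Steps most likely to fail**

Step 7 (cycloisomerisation of 9 to 10) is the main risk. The combination of 6-endo closure onto a trisubstituted alkene with exo-selective hydrogen return is untested. The same cobalt hydride can move the new exocyclic alkene into the ring, or turn the isopropenyl group of 9 into the tetrasubstituted alkene, and the cis/trans ratio of a radical closure may be lower than that of a cationic one. The fallback is a polar, stepwise closure that sets out from 9 and returns at 10. Mukaiyama hydration of the 1,1-disubstituted alkene of 9 (Co(acac)2, PhSiH3, O2, iPrOH) gives the tertiary alcohol (3S,6E,10R)-2,3,6,10-tetramethyldodec-6-en-11-yn-2-ol F1. SnCl4 in CH2Cl2 at –78 °C ionises it to the C21 cation, which cyclises through the chair and is captured by chloride on the less hindered face to give the equatorial tertiary chloride (3R)-5-[(1S,3S,6S)-6-chloro-2,2,3,6-tetramethylcyclohexyl]-3-methylpent-1-yne F2. KOtBu in THF then effects anti-E2 elimination; the ring-locked equatorial C–Cl bond has only methyl hydrogens anti-periplanar, so the exocyclic alkene 10 results.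

Step 3 (asymmetric SN2′ methylation of 3) is the second risk. The bromide carries a methyl on its central carbon, a substitution pattern for which SN2′:SN2 ratio and ee with MeMgBr are not assured. The fallback moves stereocontrol from the catalyst to the leaving group; it sets out from 2 and returns at 4. Alcohol 2 and (R)-1-(naphthalen-1-yl)ethyl isocyanate give the carbamate (2E,6E,10E)-3,7,11-trimethyl-12-({[(1R)-1-(naphthalen-1-yl)ethyl]carbamoyl}oxy)dodeca-2,6,10-trien-1-yl acetate F3. N-Deprotonation with LiN(SiMe3)2 and treatment with MeCu (from MeLi and CuI) delivers methyl intramolecularly from the carbamate-bound cuprate in a syn-SN2′ reaction, the auxiliary differentiating the alkene faces, to give 4. Acetate 4 is then cleaved to 5 with iBu2AlH as in step 3.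

Step 9 (fragment union) is the third risk. Hydroalumination of the branched alkyne 10 can be accompanied by C–H metalation, and alkenyl transfer to a hindered trisubstituted phosphate may be slow or poorly face-selective. The fallback transfers the alkynyl group instead and sets the alkene geometry afterwards; it sets out from 10 (with 11) and returns at 13. Alkyne 10 is converted to its alkynylalane (iBu2AlH, 5 mol % Et3N, hexane), which undergoes the same NHC–copper allylic substitution with 11 to give the 1,4-enyne (3S,6E,10S,13R)-10-ethenyl-2,3,6,10,13-pentamethyl-15-[(1R,3S)-2,2,3-trimethyl-6-methylidenecyclohexyl]pentadeca-1,6-dien-11-yne F4. Dissolving-metal reduction (Na, NH3/THF, –78 °C) then converts the internal alkyne into the 11E alkene without touching the isolated alkenes, giving 13.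

**Further compounds**
F1 | step 7 | (3S,6E,10R)-2,3,6,10-tetramethyldodec-6-en-11-yn-2-ol | C#C[C@H](C)CC/C=C(\C)CC[C@H](C)C(C)(C)O
F2 | step 7 | (3R)-5-[(1S,3S,6S)-6-chloro-2,2,3,6-tetramethylcyclohexyl]-3-methylpent-1-yne | C#C[C@H](C)CC[C@@H]1[C@@](C)(Cl)CC[C@H](C)C1(C)C
F3 | step 3 | (2E,6E,10E)-3,7,11-trimethyl-12-({[(1R)-1-(naphthalen-1-yl)ethyl]carbamoyl}oxy)dodeca-2,6,10-trien-1-yl acetate | CC(=O)OC/C=C(\C)CC/C=C(\C)CC/C=C(\C)COC(=O)N[C@H](C)c1cccc2ccccc12
F4 | step 9 | (3S,6E,10S,13R)-10-ethenyl-2,3,6,10,13-pentamethyl-15-[(1R,3S)-2,2,3-trimethyl-6-methylidenecyclohexyl]pentadeca-1,6-dien-11-yne | C=C[C@@](C)(C#C[C@H](C)CC[C@@H]1C(=C)CC[C@H](C)C1(C)C)CC/C=C(\C)CC[C@H](C)C(=C)C
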